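**Strategy.** The dienone ring (ring A) is disconnected between C5, the enol carbon next to quaternary C4, and C6, the carbon that later carries the methylene bridge. C5 is treated as an ester carbonyl and C6 as the methyl group of an acetyl ketone, so an acyclic triacylmethane ester closes to ring A in one dianion Dieckmann condensation. The step exploits that C4, having no hydrogen, cannot enolise toward the ester or epimerise: an enantioselective malonate alkylation sets C4 early, and the two different ester groups decide which flank becomes C3 and which C5. The aryl ketone (ring B) is then joined through a one-carbon Mannich unit.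

Key step: step 6

Assumption: enolised polyketones are drawn as the tautomer shown in their SMILES and CIP descriptors refer to that tautomer; the sense of induction in step 3 is taken by analogy with allylic halides on this malonate class, and the mirror-image catalyst is to be used if a first run shows the opposite sense.

Step 1
Reactants: 1 2,2,5-trimethyl-1,3-dioxane-4,6-dione; 2 tert-butanol
Product: 3 3-(tert-butoxy)-2-methyl-3-oxopropanoic acid (racemic)
Conditions: t-BuOH (solvent), reflux
Reagents that add atoms: none
Why: Alcoholysis of the cyclic acylal opens the ring and the hemiketal ester loses acetone, which should give the malonic half-ester.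

Step 2
Reactants: 3 3-(tert-butoxy)-2-methyl-3-oxopropanoic acid; 4 2,2-diphenylethanol
Product: 5 1-tert-butyl 3-(2,2-diphenylethyl) 2-methylmalonate (racemic)
Conditions: EDC·HCl, DMAP (cat.), CH2Cl2, 0 °C → rt
Reagents that add atoms: none
Why: Steglich-type carbodiimide esterification of the free acid with a primary alcohol should give the mixed malonate whose two esters can later be told apart.

Step 3
Reactants: 5 1-tert-butyl 3-(2,2-diphenylethyl) 2-methylmalonate; 6 1-bromo-3-methylbut-2-ene
Product: 7 1-tert-butyl 3-(2,2-diphenylethyl) (2R)-2-methyl-2-(3-methylbut-2-en-1-yl)malonate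
Conditions: (R,R)-2,6-bis(3,4,5-trifluorophenyl)-3,3',5,5'-tetrahydro-4,4'-spirobi[dinaphtho[2,1-c:1',2'-e]azepinium] bromide (5 mol %), 50% aq. KOH, toluene, −40 °C
Reagents that add atoms: none
Why: Asymmetric phase-transfer alkylation, in which the chiral spiro ammonium cation pairs with the malonate enolate and shields one face, so that SN2 attack on the primary carbon of the allylic bromide should set the quaternary center as R.

Step 4
Reactants: 7 1-tert-butyl 3-(2,2-diphenylethyl) (2R)-2-methyl-2-(3-methylbut-2-en-1-yl)malonate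
Product: 9 (2S)-3-(2,2-diphenylethoxy)-2-methyl-2-(3-methylbut-2-en-1-yl)-3-oxopropanoic acid, via trimethylsilyl ester 8 (not isolated)
Conditions: Me3SiOTf, 2,6-lutidine, CH2Cl2, 0 °C → rt; then H2O (pH 4 buffer)
Reagents that add atoms: none
Why: Silyl triflate cleavage of the tert-butyl ester by loss of 2-methylpropene gives a silyl ester that hydrolyses on work-up, the buffered medium sparing the trisubstituted alkene and the primary ester, and the stereocenter is untouched (only its CIP descriptor changes).

Step 5
Reactants: 9 (2S)-3-(2,2-diphenylethoxy)-2-methyl-2-(3-methylbut-2-en-1-yl)-3-oxopropanoic acid; 10 heptane-2,4-dione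
Product: 12 2,2-diphenylethyl (2S)-4-acetyl-2-methyl-2-(3-methylbut-2-en-1-yl)-3,5-dioxooctanoate, via acid chloride 11 (not isolated)
Conditions: (COCl)2, DMF (cat.), CH2Cl2, 0 °C → rt, evaporate; then 10, MgCl2, pyridine, CH2Cl2, 0 °C → rt; dilute HCl work-up
Reagents that add atoms: none
Why: Soft-enolisation C-acylation of the magnesium-chelated β-diketone at its central carbon by an acid chloride that has no α-hydrogen (no ketene, no racemisation) should give the triacylmethane, whose C4 is configurationally labile and left undefined.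

Step 6
Reactants: 12 2,2-diphenylethyl (2S)-4-acetyl-2-methyl-2-(3-methylbut-2-en-1-yl)-3,5-dioxooctanoate
Product: 13 (4R)-2-butanoyl-3,5-dihydroxy-4-methyl-4-(3-methylbut-2-en-1-yl)cyclohexa-2,5-dien-1-one
Conditions: LiN(i-Pr)2 (2.3 equiv), THF, −78 °C → 0 °C; then 1 M HCl
Reagents that add atoms: none
Why: The first equivalent of base gives the triacylmethanide and the second removes a proton from the acetyl methyl group, whose carbanion (future C6) adds to the ester carbonyl (future C5) with loss of 2,2-diphenylethoxide. The closest known reaction type is the γ-acylation of a β-dicarbonyl dianion run intramolecularly, that is a Dieckmann condensation of a polyketo ester as used in biomimetic phloroglucinol syntheses. Ring A closes in the 6-(enolendo)-exo-trig mode. No new stereocenter is formed: quaternary C4 carries no hydrogen, so it cannot epimerise or turn the ester into an unreactive enolate, and because the ester flank becomes C5 while the ketone flank is already C3, the configuration from step 3 is carried into the ring unchanged (the descriptor changes from S to R by priority only). The selectivity needed is closure through the acetyl methyl and not the butanoyl α-methylene, which the kinetic preference for methyl over methylene in the second deprotonation and the lower hindrance of a primary carbanion attacking a neopentyl-type ester should secure. Geminal substitution at C4 should favour cyclisation over intermolecular condensation.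

Step 7
Reactants: 14 5-methoxybenzene-1,3-diol; 15 butanenitrile
Product: 17 1-(2,4-dihydroxy-6-methoxyphenyl)butan-1-one, via ketiminium chloride 16 (not isolated)
Conditions: ZnCl2, HCl (g), Et2O, 0 °C; then H2O, reflux
Reagents that add atoms: water, O
Why: Hoesch acylation, in which the nitrilium electrophile should attack the position para to one hydroxyl (two equivalent sites) in preference to the hindered position between the two hydroxyls, and hydrolysis of the ketiminium salt gives the ketone.

Step 8
Reactants: 13 (4R)-2-butanoyl-3,5-dihydroxy-4-methyl-4-(3-methylbut-2-en-1-yl)cyclohexa-2,5-dien-1-one; 18 N,N-dimethylmethyleneiminium iodide; 17 1-(2,4-dihydroxy-6-methoxyphenyl)butan-1-one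
Product: 21 (4R)-2-butanoyl-6-[(3-butanoyl-2,6-dihydroxy-4-methoxyphenyl)methyl]-3,5-dihydroxy-4-methyl-4-(3-methylbut-2-en-1-yl)cyclohexa-2,5-dien-1-one, via Mannich base 19 (not isolated), via methylene trione 20 (not isolated)
Conditions: 18 (1.05 equiv), NaOAc (1.1 equiv), MeCN, 0 °C → rt; then 17 (2 equiv), 60 °C; dilute HCl work-up
Reagents that add atoms: none
Why: Mannich reaction at the C6 enol carbon gives the aminomethyl trione, which on warming loses dimethylamine to a 6-methylene trione (a vinylogous quinone methide), and Friedel–Crafts-type conjugate addition of the phenol through the ring carbon between its two hydroxyls should form the methylene bridge without touching C4.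

**Compound list**

1 | 2,2,5-trimethyl-1,3-dioxane-4,6-dione | CC1C(=O)OC(C)(C)OC1=O | starting material
2 | tert-butanol | CC(C)(C)O | starting material
3 | 3-(tert-butoxy)-2-methyl-3-oxopropanoic acid (racemic) | CC(C(=O)O)C(=O)OC(C)(C)C | intermediate
4 | 2,2-diphenylethanol | OCC(c1ccccc1)c1ccccc1 | starting material
5 | 1-tert-butyl 3-(2,2-diphenylethyl) 2-methylmalonate (racemic) | CC(C(=O)OC(C)(C)C)C(=O)OCC(c1ccccc1)c1ccccc1 | intermediate
6 | 1-bromo-3-methylbut-2-ene | CC(C)=CCBr | starting material
7 | 1-tert-butyl 3-(2,2-diphenylethyl) (2R)-2-methyl-2-(3-methylbut-2-en-1-yl)malonate | CC(C)(C)OC(=O)[C@](C)(CC=C(C)C)C(=O)OCC(c1ccccc1)c1ccccc1 | intermediate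
8 | 1-(2,2-diphenylethyl) 3-trimethylsilyl (2R)-2-methyl-2-(3-methylbut-2-en-1-yl)malonate | C[Si](C)(C)OC(=O)[C@](C)(CC=C(C)C)C(=O)OCC(c1ccccc1)c1ccccc1 | intermediate
9 | (2S)-3-(2,2-diphenylethoxy)-2-methyl-2-(3-methylbut-2-en-1-yl)-3-oxopropanoic acid | OC(=O)[C@](C)(CC=C(C)C)C(=O)OCC(c1ccccc1)c1ccccc1 | intermediate
10 | heptane-2,4-dione | CCCC(=O)CC(C)=O | starting material
11 | 2,2-diphenylethyl (2R)-3-chloro-2-methyl-2-(3-methylbut-2-en-1-yl)-3-oxopropanoate | ClC(=O)[C@](C)(CC=C(C)C)C(=O)OCC(c1ccccc1)c1ccccc1 | intermediate
12 | 2,2-diphenylethyl (2S)-4-acetyl-2-methyl-2-(3-methylbut-2-en-1-yl)-3,5-dioxooctanoate (C4 labile, undefined) | CCCC(=O)C(C(C)=O)C(=O)[C@](C)(CC=C(C)C)C(=O)OCC(c1ccccc1)c1ccccc1 | intermediate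
13 | (4R)-2-butanoyl-3,5-dihydroxy-4-methyl-4-(3-methylbut-2-en-1-yl)cyclohexa-2,5-dien-1-one | CCCC(=O)C1=C(O)[C@](C)(CC=C(C)C)C(O)=CC1=O | intermediate
14 | 5-methoxybenzene-1,3-diol | COc1cc(O)cc(O)c1 | starting material
15 | butanenitrile | CCCC#N | starting material
16 | 1-(2,4-dihydroxy-6-methoxyphenyl)butan-1-iminium chloride | CCCC(=[NH2+])c1c(O)cc(O)cc1OC.[Cl-] | intermediate
17 | 1-(2,4-dihydroxy-6-methoxyphenyl)butan-1-one | CCCC(=O)c1c(O)cc(O)cc1OC | intermediate
18 | N,N-dimethylmethyleneiminium iodide | C[N+](C)=C.[I-] | starting material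
19 | (4R)-2-butanoyl-6-[(dimethylamino)methyl]-3,5-dihydroxy-4-methyl-4-(3-methylbut-2-en-1-yl)cyclohexa-2,5-dien-1-one | CCCC(=O)C1=C(O)[C@](C)(CC=C(C)C)C(O)=C(CN(C)C)C1=O | intermediate
20 | (4S)-2-butanoyl-3-hydroxy-4-methyl-4-(3-methylbut-2-en-1-yl)-6-methylidenecyclohex-2-ene-1,5-dione | CCCC(=O)C1=C(O)[C@](C)(CC=C(C)C)C(=O)C(=C)C1=O | intermediate
21 | (4R)-2-butanoyl-6-[(3-butanoyl-2,6-dihydroxy-4-methoxyphenyl)methyl]-3,5-dihydroxy-4-methyl-4-(3-methylbut-2-en-1-yl)cyclohexa-2,5-dien-1-one | CCCC(=O)C1=C(O)[C@](C)(CC=C(C)C)C(O)=C(Cc2c(O)cc(OC)c(C(=O)CCC)c2O)C1=O | target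

**Step count and risks**

Total steps: 8. Longest linear sequence: 7 (steps 1 to 6, then step 8); step 7 is a one-step side branch.

Steps most likely to fail:

1. Step 6. The second deprotonation may occur partly at the butanoyl α-methylene, so that the ring closes through the wrong carbon, or the strong base may attack the 2,2-diphenylethyl ester before cyclisation. Fallback: setting out from acid chloride 11, the nucleophilic carbon is made a doubly activated methylene. Methyl 3,5-dioxooctanoate F1 (from the dianion of methyl acetoacetate, NaH then n-BuLi, and methyl butanoate) is C-acylated at its C4 with 11 (MgCl2, pyridine) to give 1-(2,2-diphenylethyl) 7-methyl (2S)-4-butanoyl-2-methyl-2-(3-methylbut-2-en-1-yl)-3,5-dioxoheptanedioate F2. NaH in THF should then close ring A through the carbanion between ketone and methyl ester, giving methyl (3S)-5-butanoyl-2,4-dihydroxy-3-methyl-3-(3-methylbut-2-en-1-yl)-6-oxocyclohexa-1,4-diene-1-carboxylate F3. Saponification with aqueous NaOH, then acidification and loss of carbon dioxide, comes back to the route at 13.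

2. Step 8. The methylene trione may attack arene 17 at C5 instead of C3, alkylate it twice, or be intercepted by unreacted 13 to give the symmetric dimer. Fallback: setting out from 13, the bridging carbon is brought in on the arene, where symmetry fixes its position. 2,4,6-Trihydroxybenzaldehyde is methylated at the 4-hydroxyl (Me2SO4, K2CO3, acetone) to 2,6-dihydroxy-4-methoxybenzaldehyde F4, whose two open ring positions are equivalent. Friedel–Crafts acylation (butanoic anhydride, BF3·OEt2) should give 3-butanoyl-2,6-dihydroxy-4-methoxybenzaldehyde F5. Three-component reductive alkylation of 13 with F5 (L-proline cat., Hantzsch ester, CH2Cl2) passes through the arylidene trione (4S)-2-butanoyl-6-[(3-butanoyl-2,6-dihydroxy-4-methoxyphenyl)methylidene]-3-hydroxy-4-methyl-4-(3-methylbut-2-en-1-yl)cyclohex-2-ene-1,5-dione F6 (alkene geometry undefined), which is reduced in situ, and comes back at 21.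

3. Step 5. The hindered acid chloride may acylate the diketone on oxygen or react too slowly, and the triacylmethane may lose its acetyl group during work-up. Fallback: setting out from acid 9, the large acyl group is attached first and the small one last. 1,1'-Carbonyldiimidazole in THF gives 2,2-diphenylethyl (2S)-3-(imidazol-1-yl)-2-methyl-2-(3-methylbut-2-en-1-yl)-3-oxopropanoate F7, which acylates the kinetic lithium enolate of pentan-2-one (LiN(i-Pr)2, THF, −78 °C) to give 2,2-diphenylethyl (2S)-2-methyl-2-(3-methylbut-2-en-1-yl)-3,5-dioxooctanoate F8. C-acetylation of F8 at C4 (acetyl chloride, MgCl2, pyridine) comes back at 12.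

**Further compounds**

F1 | step 6 | methyl 3,5-dioxooctanoate | CCCC(=O)CC(=O)CC(=O)OC
F2 | step 6 | 1-(2,2-diphenylethyl) 7-methyl (2S)-4-butanoyl-2-methyl-2-(3-methylbut-2-en-1-yl)-3,5-dioxoheptanedioate | CCCC(=O)C(C(=O)CC(=O)OC)C(=O)[C@](C)(CC=C(C)C)C(=O)OCC(c1ccccc1)c1ccccc1
F3 | step 6 | methyl (3S)-5-butanoyl-2,4-dihydroxy-3-methyl-3-(3-methylbut-2-en-1-yl)-6-oxocyclohexa-1,4-diene-1-carboxylate | CCCC(=O)C1=C(O)[C@](C)(CC=C(C)C)C(O)=C(C(=O)OC)C1=O
F4 | step 8 | 2,6-dihydroxy-4-methoxybenzaldehyde | COc1cc(O)c(C=O)c(O)c1
F5 | step 8 | 3-butanoyl-2,6-dihydroxy-4-methoxybenzaldehyde | CCCC(=O)c1c(OC)cc(O)c(C=O)c1O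
F6 | step 8 | (4S)-2-butanoyl-6-[(3-butanoyl-2,6-dihydroxy-4-methoxyphenyl)methylidene]-3-hydroxy-4-methyl-4-(3-methylbut-2-en-1-yl)cyclohex-2-ene-1,5-dione | CCCC(=O)C1=C(O)[C@](C)(CC=C(C)C)C(=O)C(=Cc2c(O)cc(OC)c(C(=O)CCC)c2O)C1=O
F7 | step 5 | 2,2-diphenylethyl (2S)-3-(imidazol-1-yl)-2-methyl-2-(3-methylbut-2-en-1-yl)-3-oxopropanoate | O=C(n1ccnc1)[C@](C)(CC=C(C)C)C(=O)OCC(c1ccccc1)c1ccccc1
F8 | step 5 | 2,2-diphenylethyl (2S)-2-methyl-2-(3-methylbut-2-en-1-yl)-3,5-dioxooctanoate | CCCC(=O)CC(=O)[C@](C)(CC=C(C)C)C(=O)OCC(c1ccccc1)c1ccccc1
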